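## Retrosynthetic overview

- Target ⇐ trans-semireduction of a C12≡C13 lactone ynediol. The alkyne masks the 12E alkene so that C11 is not allylic during the cationic step.
- Lactone ynediol ⇐ one cationic cascade on an acyclic C22 tert-butyl (4Z,7E)-dien-12-ynoate carrying a (10R,11S)-cis-epoxide. Electrophilic C10 is attacked by the 7,8-alkene (cyclopropane, first ring) and the C1 carboxyl traps C7 (eight-membered lactone, second ring), the bond set and order of the proposed biogenesis. Anti addition across a 7E alkene is what the 7R,8R,10R array requires (a 7Z alkene would give the 7-epimer), and the epoxide fixes C10 and C11.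
- Cascade substrate ⇐ catalyst-controlled alkynylation of (Z)-non-3-enal (sets C14) by a C1–C13 epoxy alkyne ⇐ Sharpless epoxidation, oxidation and one-carbon homologation of a (4Z,7E,10Z)-trienol.
- Trienol ⇐ semihydrogenation of an ene-diyne made by two copper couplings of (E)-1,4-dibromobut-2-ene with tert-butyl pent-4-ynoate and propargyl alcohol.

Assumption: fatty-acid numbering is used in the text (C1 = lactone carbonyl, C7 = lactone carbinol, C8/C9/C10 = cyclopropane, C22 = methyl), and tert-butyl pent-4-ynoate is bought as such.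

## Route

Step 1
Reactants: 1 tert-butyl pent-4-ynoate; 2 (E)-1,4-dibromobut-2-ene (4 equiv)
Product: 3 tert-butyl (E)-9-bromonon-7-en-4-ynoate
Conditions: CuI (10 mol%), K2CO3 (1.5 equiv), n-Bu4NBr (10 mol%), DMF, 23 °C, slow addition of 1
Reagents that add atoms: none
Why: Copper acetylide alkylation of a primary allylic bromide (Jeffery-type SN2 alkynyl–allyl coupling) gives the skipped enyne with the E geometry of 2 carried over, and the excess of symmetrical 2 keeps double coupling low.

Step 2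
Reactants: 3 tert-butyl (E)-9-bromonon-7-en-4-ynoate; 4 prop-2-yn-1-ol (1.5 equiv)
Product: 5 tert-butyl (E)-12-hydroxydodec-7-ene-4,10-diynoate
Conditions: CuI (10 mol%), K2CO3 (1.5 equiv), n-Bu4NBr (10 mol%), DMF, 23 °C
Reagents that add atoms: none
Why: The same copper acetylide SN2 coupling on the remaining allylic bromide completes the C1–C12 ene-diyne without touching the E alkene or the ester.

Step 3
Reactants: 5 tert-butyl (E)-12-hydroxydodec-7-ene-4,10-diynoate
Product: 6 tert-butyl (4Z,7E,10Z)-12-hydroxydodeca-4,7,10-trienoate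
Conditions: H2 (1 atm, 2 equiv uptake), Ni(OAc)2·4H2O (20 mol%), NaBH4 (20 mol%), ethylenediamine, EtOH, 23 °C (Ni2B formed in the flask)
Reagents that add atoms: none
Why: Nickel boride semihydrogenation (syn addition of H2, Brown catalyst) turns both alkynes into Z alkenes and leaves the isolated E alkene alone.

Step 4
Reactants: 6 tert-butyl (4Z,7E,10Z)-12-hydroxydodeca-4,7,10-trienoate
Product: 7 tert-butyl (4Z,7E)-9-[(2R,3S)-3-(hydroxymethyl)oxiran-2-yl]nona-4,7-dienoate (cis-epoxide, 10R,11S)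
Conditions: Ti(OiPr)4 (10 mol%), L-(+)-diethyl tartrate (14 mol%), t-BuOOH (2 equiv, in decane), 4 Å MS, CH2Cl2, −20 °C, 48 h
Reagents that add atoms: tert-butyl hydroperoxide, CC(C)(C)OO
Why: Katsuki–Sharpless asymmetric epoxidation oxidises only the allylic alkene, and L-(+)-tartrate on a Z-allylic alcohol gives the (2S,3R)-epoxy alcohol, that is 10R,11S (about 85–90% ee expected; the minor enantiomer is removed as a diastereomer after step 8).

Step 5
Reactants: 7 tert-butyl (4Z,7E)-9-[(2R,3S)-3-(hydroxymethyl)oxiran-2-yl]nona-4,7-dienoate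
Product: 8 tert-butyl (4Z,7E)-9-[(2R,3R)-3-formyloxiran-2-yl]nona-4,7-dienoate (same geometry; the C11 descriptor changes by CIP priority only)
Conditions: Dess–Martin periodinane (1.3 equiv), pyridine, CH2Cl2, 0 °C
Reagents that add atoms: none
Why: Buffered Dess–Martin oxidation gives the cis-epoxy aldehyde under neutral conditions that neither open nor epimerise the epoxide.

Step 6
Reactants: 8 tert-butyl (4Z,7E)-9-[(2R,3R)-3-formyloxiran-2-yl]nona-4,7-dienoate
Product: 9 tert-butyl (4Z,7E)-9-[(2R,3S)-3-ethynyloxiran-2-yl]nona-4,7-dienoate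
Conditions: dimethyl (1-diazo-2-oxopropyl)phosphonate (1.3 equiv), K2CO3 (2 equiv), MeOH, 0 → 23 °C
Reagents that add atoms: Ohira–Bestmann reagent (dimethyl (1-diazo-2-oxopropyl)phosphonate), CC(=O)C(=[N+]=[N-])P(=O)(OC)OC
Why: Seyferth–Gilbert homologation in the Ohira–Bestmann variant converts the aldehyde into the terminal alkyne (C12≡C13); the oxirane C–H is not acidic enough to epimerise, and the tert-butyl ester resists methanolysis.

Step 7
Reactants: 10 (Z)-non-3-en-1-ol
Product: 11 (Z)-non-3-enal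
Conditions: Dess–Martin periodinane (1.2 equiv), CH2Cl2, 0 °C, 30 min, used crude at once
Reagents that add atoms: none
Why: Dess–Martin oxidation gives the skipped enal without base, so the Z alkene does not move into conjugation.

Step 8
Reactants: 9 tert-butyl (4Z,7E)-9-[(2R,3S)-3-ethynyloxiran-2-yl]nona-4,7-dienoate; 11 (Z)-non-3-enal (2 equiv, added over 2 h)
Product: 12 tert-butyl (4Z,7E)-9-[(2R,3S)-3-[(3S,5Z)-3-hydroxyundec-5-en-1-yn-1-yl]oxiran-2-yl]nona-4,7-dienoate
Conditions: Me2Zn (1.5 equiv), (R,R)-ProPhenol (20 mol%), Ph3P=O (40 mol%), toluene, 23 °C (1 h, alkynylzinc formation), then 11, 4 °C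
Reagents that add atoms: none
Why: Zinc–ProPhenol catalysed addition of the alkynylzinc (Trost asymmetric alkynylation) to the Re face of the aldehyde sets 14S under catalyst control, and the amine-free conditions leave the ester, the epoxide and the skipped Z alkene alone.

Step 9
Reactants: 12 tert-butyl (4Z,7E)-9-[(2R,3S)-3-[(3S,5Z)-3-hydroxyundec-5-en-1-yn-1-yl]oxiran-2-yl]nona-4,7-dienoate
Product: 14 (5Z,8R)-8-[(1R,2R)-2-[(1R,4S,6Z)-1,4-dihydroxydodec-6-en-2-yn-1-yl]cyclopropyl]-3,4,7,8-tetrahydro-2H-oxocin-2-one, via O-tert-butyl lactonium zwitterion 13 (not isolated)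
Conditions: BF3·OEt2 (20 mol%), CH2Cl2/(CF3)2CHOH (4:1), 0.002 M, −40 → 0 °C, then aqueous NaHCO3
Reagents that add atoms: none
Why: Proposed new method: acid activation of the cis-epoxide makes C10 electrophilic and the homoallylic 7E alkene attacks it from the back (inversion, C10 becomes R, the C11–O bond is untouched) to give the trans-cyclopropylcarbinyl cation, which the ester carbonyl captures at C7 anti to the new C8–C10 bond (anti addition across the E alkene gives 7R,8R) before isobutene is lost; opening at C11 is disfavoured because the sp-carbon substituent is inductively deactivating and offers no allylic stabilisation, and the closest known chemistry is epoxide-initiated cation–olefin cyclisation combined with the homoallyl → cyclopropylcarbinyl closure terminated by a carboxyl group to six-membered cyclopropyl lactones, here stretched to an eight-membered ring.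

Step 10
Reactants: 14 (5Z,8R)-8-[(1R,2R)-2-[(1R,4S,6Z)-1,4-dihydroxydodec-6-en-2-yn-1-yl]cyclopropyl]-3,4,7,8-tetrahydro-2H-oxocin-2-one
Product: 15 (5Z,8R)-8-[(1R,2R)-2-[(1S,2E,4S,6Z)-1,4-dihydroxydodeca-2,6-dien-1-yl]cyclopropyl]-3,4,7,8-tetrahydro-2H-oxocin-2-one (target; C11 is now S by CIP priority only)
Conditions: CrSO4 (6 equiv, aqueous), DMF, 23 °C, argon
Reagents that add atoms: none
Why: Hydroxyl-assisted trans-reduction of the alkyne by divalent chromium (chromous sulfate reduction of a but-2-yne-1,4-diol unit) gives only the E alkene and leaves the lactone, the cyclopropane, the isolated Z alkenes and all stereocentres untouched.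

## Compound list

1 | tert-butyl pent-4-ynoate | C#CCCC(=O)OC(C)(C)C | starting material
2 | (E)-1,4-dibromobut-2-ene | BrC/C=C/CBr | starting material
3 | tert-butyl (E)-9-bromonon-7-en-4-ynoate | BrC/C=C/CC#CCCC(=O)OC(C)(C)C | intermediate
4 | prop-2-yn-1-ol | C#CCO | starting material
5 | tert-butyl (E)-12-hydroxydodec-7-ene-4,10-diynoate | OCC#CC/C=C/CC#CCCC(=O)OC(C)(C)C | intermediate
6 | tert-butyl (4Z,7E,10Z)-12-hydroxydodeca-4,7,10-trienoate | OC/C=C\C/C=C/C/C=C\CCC(=O)OC(C)(C)C | intermediate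
7 | tert-butyl (4Z,7E)-9-[(2R,3S)-3-(hydroxymethyl)oxiran-2-yl]nona-4,7-dienoate | OC[C@@H]1O[C@@H]1C/C=C/C/C=C\CCC(=O)OC(C)(C)C | intermediate
8 | tert-butyl (4Z,7E)-9-[(2R,3R)-3-formyloxiran-2-yl]nona-4,7-dienoate | O=C[C@@H]1O[C@@H]1C/C=C/C/C=C\CCC(=O)OC(C)(C)C | intermediate
9 | tert-butyl (4Z,7E)-9-[(2R,3S)-3-ethynyloxiran-2-yl]nona-4,7-dienoate | C#C[C@@H]1O[C@@H]1C/C=C/C/C=C\CCC(=O)OC(C)(C)C | intermediate
10 | (Z)-non-3-en-1-ol | CCCCC/C=C\CCO | starting material
11 | (Z)-non-3-enal | CCCCC/C=C\CC=O | intermediate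
12 | tert-butyl (4Z,7E)-9-[(2R,3S)-3-[(3S,5Z)-3-hydroxyundec-5-en-1-yn-1-yl]oxiran-2-yl]nona-4,7-dienoate | CCCCC/C=C\C[C@H](O)C#C[C@@H]1O[C@@H]1C/C=C/C/C=C\CCC(=O)OC(C)(C)C | intermediate
13 | O-tert-butyl lactonium zwitterion (lactone carbonyl O-tert-butylated, C11–O bound to BF3) | CCCCC/C=C\C[C@H](O)C#C[C@H](O[B-](F)(F)F)[C@@H]1C[C@H]1[C@H]1C/C=C\CCC(=[O+]C(C)(C)C)O1 | intermediate (not isolated)
14 | (5Z,8R)-8-[(1R,2R)-2-[(1R,4S,6Z)-1,4-dihydroxydodec-6-en-2-yn-1-yl]cyclopropyl]-3,4,7,8-tetrahydro-2H-oxocin-2-one | CCCCC/C=C\C[C@H](O)C#C[C@H](O)[C@@H]1C[C@H]1[C@H]1C/C=C\CCC(=O)O1 | intermediate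
15 | (5Z,8R)-8-[(1R,2R)-2-[(1S,2E,4S,6Z)-1,4-dihydroxydodeca-2,6-dien-1-yl]cyclopropyl]-3,4,7,8-tetrahydro-2H-oxocin-2-one | CCCCC/C=C\C[C@H](O)/C=C/[C@H](O)[C@@H]1C[C@H]1[C@H]1C/C=C\CCC(=O)O1 | target

## Step count and risks

Total steps: 10. Longest linear sequence: 9 (steps 1–6, 8, 9, 10); step 7 is a one-step side branch.

The three steps most likely to fail:

**Step 9 (cascade).** The eight-membered ring must close faster than elimination or external capture of the C7 cation. The face of C7 is only controlled if capture is concerted with, or directly follows, cyclopropane closure. Opening at C11 or a hydride shift to a ketone can compete. Fallback, from 12 back to 14, separates lactone formation from the cationic step: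
- The BF3·OEt2/(CF3)2CHOH cyclopropanation is run with chloroacetic acid (10 equiv) as external trap to give the 7-chloroacetate diol tert-butyl ester F1.
- TBSOTf (5 equiv)/2,6-lutidine silylates both hydroxyls and converts the tert-butyl ester into the silyl ester, giving the tris-silyl chloroacetate F2.
- K2CO3 in MeOH/H2O removes the chloroacetate and the silyl ester to give the 7-hydroxy acid bis-silyl ether F3.
- Yamaguchi lactonisation (2,4,6-trichlorobenzoyl chloride, Et3N, then DMAP, toluene, high dilution), with C7 as the only free hydroxyl, gives the bis-silyl lactone F4.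
- HF·pyridine in THF removes both silyl ethers and returns to 14.

**Step 8 (alkynylation).** The skipped enal 11 can isomerise to the conjugated enal or self-condense, unbranched aldehydes give moderate ee, and the sense of induction for this aldehyde has to be confirmed (Mosher ester). Fallback, from 9 back to 12, uses a neutral coupling and sets C14 by reduction:
- N-iodosuccinimide with AgNO3 (10 mol%) in acetone gives the iodoalkyne F5.
- Nozaki–Hiyama–Kishi addition to 11 (CrCl2, NiCl2 (1 mol%), THF) gives the C14-epimeric propargylic alcohols F6.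
- Dess–Martin periodinane gives the ynone F7.
- (S)-Alpine-borane (from (−)-α-pinene, neat or THF, 23 °C) reduces F7 to the 14S alcohol 12.

**Step 10 (trans-reduction).** Reduction may stall on this hindered ynediol, or the lactone may hydrolyse in the acidic aqueous medium. Fallback, from 14 back to 15, goes through a vinylsilane:
- Trans-hydrosilylation with BnMe2SiH and [Cp*Ru(MeCN)3]PF6 (5 mol%) in CH2Cl2 gives the (Z)-vinylsilane F8 (or its 12-silyl regioisomer, which converges).
- Protodesilylation with AgF in THF/MeOH/H2O proceeds with retention and gives the E alkene 15.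

## Further compounds

F1 | step 9 | tert-butyl (4Z,7R)-7-(chloroacetoxy)-7-[(1R,2R)-2-[(1R,4S,6Z)-1,4-dihydroxydodec-6-en-2-yn-1-yl]cyclopropyl]hept-4-enoate | CCCCC/C=C\C[C@H](O)C#C[C@H](O)[C@@H]1C[C@H]1[C@@H](C/C=C\CCC(=O)OC(C)(C)C)OC(=O)CCl
F2 | step 9 | tert-butyldimethylsilyl ester of the 11,14-bis(tert-butyldimethylsilyl) ether of the 7-chloroacetate (tris-silyl compound) | CCCCC/C=C\C[C@H](O[Si](C)(C)C(C)(C)C)C#C[C@H](O[Si](C)(C)C(C)(C)C)[C@@H]1C[C@H]1[C@@H](C/C=C\CCC(=O)O[Si](C)(C)C(C)(C)C)OC(=O)CCl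
F3 | step 9 | (4Z,7R)-7-hydroxy-7-[(1R,2R)-2-[(1R,4S,6Z)-1,4-bis(tert-butyldimethylsilyloxy)dodec-6-en-2-yn-1-yl]cyclopropyl]hept-4-enoic acid | CCCCC/C=C\C[C@H](O[Si](C)(C)C(C)(C)C)C#C[C@H](O[Si](C)(C)C(C)(C)C)[C@@H]1C[C@H]1[C@H](O)C/C=C\CCC(=O)O
F4 | step 9 | 11,14-bis(tert-butyldimethylsilyl) ether of lactone 14 | CCCCC/C=C\C[C@H](O[Si](C)(C)C(C)(C)C)C#C[C@H](O[Si](C)(C)C(C)(C)C)[C@@H]1C[C@H]1[C@H]1C/C=C\CCC(=O)O1
F5 | step 8 | tert-butyl (4Z,7E)-9-[(2R,3S)-3-(iodoethynyl)oxiran-2-yl]nona-4,7-dienoate | IC#C[C@@H]1O[C@@H]1C/C=C/C/C=C\CCC(=O)OC(C)(C)C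
F6 | step 8 | tert-butyl (4Z,7E)-9-[(2R,3S)-3-[(5Z)-3-hydroxyundec-5-en-1-yn-1-yl]oxiran-2-yl]nona-4,7-dienoate, mixture of C14 epimers | CCCCC/C=C\CC(O)C#C[C@@H]1O[C@@H]1C/C=C/C/C=C\CCC(=O)OC(C)(C)C
F7 | step 8 | tert-butyl (4Z,7E)-9-[(2R,3S)-3-[(5Z)-3-oxoundec-5-en-1-yn-1-yl]oxiran-2-yl]nona-4,7-dienoate | CCCCC/C=C\CC(=O)C#C[C@@H]1O[C@@H]1C/C=C/C/C=C\CCC(=O)OC(C)(C)C
F8 | step 10 | 13-[benzyl(dimethyl)silyl] (12Z)-vinylsilane of 15 (C11 and C14 trans across C12=C13) | CCCCC/C=C\C[C@H](O)/C(=C/[C@H](O)[C@@H]1C[C@H]1[C@H]1C/C=C\CCC(=O)O1)[Si](C)(C)Cc1ccccc1
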